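**Direct plan and its weak points**

A direct plan would close the pyranone first and arylate it afterwards: acetophenone A1 would be condensed with DMF-DMA and cyclised to 5,6,7-trimethoxychromone A2.
Bromide A3 would be deprotonated between its 2- and 4-methoxy groups, borylated and oxidised to bromophenol A4.
Zincation of A2 at C2 and Negishi coupling with A4 would give the 5-O-methyl flavone A5, and BCl3 would then free the 5-OH.
- Weak, the hydroxylation of ring B by deprotonation of A3: the hydrogen flanked by Br and OMe competes with the one between two OMe groups, and an ortho-bromo aryllithium can lose LiBr to an aryne or let bromine migrate.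
- Weak, the Negishi union: the free OH of A4 would protonate the chromenylzinc (hence an excess of the more advanced partner), while oxidative addition into the electron-rich, di-ortho-substituted bromide would be slow.
- Weak, the final BCl3 cleavage: a methyl group carried from the start would be removed at the very end, one of six OMe, beside a ring-B phenol that also binds boron, so over-cleavage would cost finished material.

**Retrosynthetic overview of the new route**

Ring C (O1, C2, C3, C4, C4a, C8a) is cut at three bonds at once, C4a–C4, C4–C3 and O1–C2: a ring-A iodophenol, carbon monoxide (the C4 carbonyl) and a ring-B ethynylphenol (C3, C2) are joined in the last step.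
Rings A and B are bought as arenes; ring C is the only ring formed and it closes last.
Both arenes are 2-substituted 3-hydroxy-4,5-dimethoxyphenyl units (ring A: C8a–O, C4a, 5-OH, 6,7-OMe; ring B: C1', 2'-OMe, 3'-OH, 4',5'-OMe), so one iodination of one commercial aldehyde serves both. For ring B the iodide becomes 2'-OMe and CHO the alkyne; for ring A the iodide becomes C4a and CHO is oxidised out to the O1 phenol.
The 3'-OH and 5-OH come from the starting phenol and are never methylated: no aryl deprotonation beside a halogen, no carbanion coupling beside a free phenol, no late ether cleavage. The 5-oxygen is held as a pivalate that fixes which oxygen closes ring C.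

Key step: step 6

Remark: the enaminone that forms in the last step is drawn as its E isomer; its push–pull double bond isomerises freely and either isomer can close.

**Route**

Step 1
Reactants: 1 3-hydroxy-4,5-dimethoxybenzaldehyde
Product: 2 3-hydroxy-2-iodo-4,5-dimethoxybenzaldehyde
Conditions: ICl (1.1 equiv), pyridine, 1,4-dioxane, 0 °C → rt
Reagents that add atoms: iodine monochloride, ClI
Why: Electrophilic aromatic iodination in which the free phenol should direct iodine to its ortho carbon C2, between OH and CHO and para to the 5-methoxy group, as in the 2-halogenation of isovanillin, while C6 is hindered by the in-plane 5-methoxy group.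

Step 2
Reactants: 2 3-hydroxy-2-iodo-4,5-dimethoxybenzaldehyde
Product: 3 3-hydroxy-2,4,5-trimethoxybenzaldehyde
Conditions: NaOMe (5 equiv, 25% in MeOH), CuCl (0.2 equiv), DMF, 110 °C; then aq. HCl
Reagents that add atoms: sodium methoxide, C[O-].[Na+]
Why: Copper-catalysed Ullmann-type C–O coupling of the kind that turns 5-halovanillins into syringaldehyde: the iodide is activated by the ortho formyl group, and the phenol reacts as its sodium salt and needs no protection.

Step 3
Reactants: 3 3-hydroxy-2,4,5-trimethoxybenzaldehyde
Product: 4 3-ethynyl-2,5,6-trimethoxyphenol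
Conditions: dimethyl (1-diazo-2-oxopropyl)phosphonate (1.5 equiv), K2CO3 (3 equiv), MeOH, 0 °C → rt
Reagents that add atoms: dimethyl (1-diazo-2-oxopropyl)phosphonate, CC(=O)C(=[N+]=[N-])P(=O)(OC)OC
Why: Seyferth–Gilbert homologation in its Ohira–Bestmann form: the diazophosphonate anion freed by methoxide olefinates the aldehyde and the diazoalkene loses N2 with 1,2-hydrogen shift to the terminal alkyne, the phenol (meta to the aldehyde) being only deprotonated.

Step 4
Reactants: 2 3-hydroxy-2-iodo-4,5-dimethoxybenzaldehyde
Product: 5 3-formyl-2-iodo-5,6-dimethoxyphenyl 2,2-dimethylpropanoate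
Conditions: PivCl (1.3 equiv), Et3N (2 equiv), DMAP (0.1 equiv), CH2Cl2, 0 °C → rt
Reagents that add atoms: pivaloyl chloride, CC(C)(C)C(=O)Cl
Why: DMAP-catalysed acylation of the phenol, whose hindered pivalate marks this oxygen as the later 5-OH and keeps it out of the ring closure.

Step 5
Reactants: 5 3-formyl-2-iodo-5,6-dimethoxyphenyl 2,2-dimethylpropanoate
Product: 7 3-hydroxy-2-iodo-5,6-dimethoxyphenyl 2,2-dimethylpropanoate, via aryl formate 6 (not isolated)
Conditions: mCPBA (1.2 equiv), CH2Cl2, 0 °C → rt; then MeOH, Et3N (0.2 equiv), 0 °C
Reagents that add atoms: 3-chloroperoxybenzoic acid, OOC(=O)c1cccc(Cl)c1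
Why: Baeyer–Villiger oxidation (Dakin-type) in which the electron-rich aryl group, para-methoxy to the carbonyl, migrates in the Criegee adduct to give formate 6, which amine-catalysed methanolysis should cleave much faster than the di-ortho-substituted pivalate.

Step 6
Reactants: 7 3-hydroxy-2-iodo-5,6-dimethoxyphenyl 2,2-dimethylpropanoate; 4 3-ethynyl-2,5,6-trimethoxyphenol
Product: 11 psiadiarabicin (5-hydroxy-2-(3-hydroxy-2,4,5-trimethoxyphenyl)-6,7-dimethoxy-4H-chromen-4-one), via ynone 8 (not isolated), via enaminone 9 (not isolated), via pivalate flavone 10 (not isolated)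
Conditions: 7 (1.0 equiv), 4 (1.3 equiv), PdCl2(dppf) (5 mol %), CO (10 bar), Et2NH, 70 °C; then vent, MeOH, K2CO3 (0.3 equiv), rt
Reagents that add atoms: carbon monoxide, [C-]#[O+]
Why: Palladium-catalysed carbonylative annulation of an o-iodophenol with a terminal alkyne, a known three-component flavone synthesis: zerovalent palladium formed in the flask inserts into the C4a–I bond, CO inserts to give the aroylpalladium, and the alkynyl group of 4 (deprotonated by the amine) is transferred and reductively eliminated to give ynone 8, so that C4a–C4 and C4–C3 form at the metal. Diethylamine then adds to the ynone to give enaminone 9, and the only free ring-A phenol (C8a–OH) attacks its β-carbon (6-exo-trig) and expels the amine, which closes ring C through O1–C2 as a formal 6-endo-dig closure. No stereocentre is formed. Three selectivities are needed: CO insertion before alkynyl transfer (CO pressure, copper-free conditions and the two ortho substituents should slow direct coupling), pyranone instead of 5-exo aurone (secured by the secondary amine through 9), and closure by the right oxygen (secured because the other ortho oxygen is the pivalate, which removes the 6,7- versus 7,8-dimethoxy ambiguity of a free resorcinol). Both phenols that the target keeps are tolerated since no carbanion base is present, and methanolysis in the same flask should then remove the pivalate from the peri position of 10 to give 11.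

**Compound list**

1 | 3-hydroxy-4,5-dimethoxybenzaldehyde | O=Cc1cc(O)c(OC)c(OC)c1 | starting material
2 | 3-hydroxy-2-iodo-4,5-dimethoxybenzaldehyde | O=Cc1cc(OC)c(OC)c(O)c1I | intermediate
3 | 3-hydroxy-2,4,5-trimethoxybenzaldehyde | O=Cc1cc(OC)c(OC)c(O)c1OC | intermediate
4 | 3-ethynyl-2,5,6-trimethoxyphenol | C#Cc1cc(OC)c(OC)c(O)c1OC | intermediate
5 | 3-formyl-2-iodo-5,6-dimethoxyphenyl 2,2-dimethylpropanoate | O=Cc1cc(OC)c(OC)c(OC(=O)C(C)(C)C)c1I | intermediate
6 | 3-(formyloxy)-2-iodo-5,6-dimethoxyphenyl 2,2-dimethylpropanoate | O=COc1cc(OC)c(OC)c(OC(=O)C(C)(C)C)c1I | intermediate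
7 | 3-hydroxy-2-iodo-5,6-dimethoxyphenyl 2,2-dimethylpropanoate | Oc1cc(OC)c(OC)c(OC(=O)C(C)(C)C)c1I | intermediate
8 | 3-hydroxy-2-[3-(3-hydroxy-2,4,5-trimethoxyphenyl)prop-2-ynoyl]-5,6-dimethoxyphenyl 2,2-dimethylpropanoate | CC(C)(C)C(=O)Oc1c(OC)c(OC)cc(O)c1C(=O)C#Cc1cc(OC)c(OC)c(O)c1OC | intermediate
9 | 2-[(2E)-3-(diethylamino)-3-(3-hydroxy-2,4,5-trimethoxyphenyl)prop-2-enoyl]-3-hydroxy-5,6-dimethoxyphenyl 2,2-dimethylpropanoate | CCN(CC)/C(c1cc(OC)c(OC)c(O)c1OC)=C/C(=O)c1c(O)cc(OC)c(OC)c1OC(=O)C(C)(C)C | intermediate
10 | 2-(3-hydroxy-2,4,5-trimethoxyphenyl)-6,7-dimethoxy-4-oxo-4H-chromen-5-yl 2,2-dimethylpropanoate | COc1cc(-c2cc(=O)c3c(OC(=O)C(C)(C)C)c(OC)c(OC)cc3o2)c(OC)c(O)c1OC | intermediate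
11 | psiadiarabicin, 5-hydroxy-2-(3-hydroxy-2,4,5-trimethoxyphenyl)-6,7-dimethoxy-4H-chromen-4-one | COc1cc(-c2cc(=O)c3c(O)c(OC)c(OC)cc3o2)c(OC)c(O)c1OC | target

**Step count and risks**

Total step count: 6. Longest linear sequence: 4 (steps 1, 2, 3, 6 or steps 1, 4, 5, 6).

Steps most likely to fail:

1. Step 6. The aroylpalladium may be captured by diethylamine (amide formation), or the alkyne may couple without CO insertion and cyclise to a benzofuran, faster than acyl–alkynyl coupling at the di-ortho-substituted iodide; early aminolysis of the pivalate would also free the second phenol. Fallback from 7: palladium-catalysed aminocarbonylation (PdCl2(dppf), CO, N,O-dimethylhydroxylamine hydrochloride, Et3N, toluene, 80 °C) would give the N-methoxy-N-methyl amide 3-hydroxy-2-[methoxy(methyl)carbamoyl]-5,6-dimethoxyphenyl 2,2-dimethylpropanoate F5. Addition of the dilithium salt of 4 (n-BuLi, THF, −78 → 0 °C, with one more equivalent of base for the phenol of F5) would then form the C4–C3 bond by nucleophilic acyl substitution and return to the route at 8, which Et2NH closes and methanolysis converts to 11 as in step 6.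

2. Step 1. Iodination may occur at C6 (para to the phenol) or twice, which would misplace the substituents of both rings. Fallback from 1: MOMCl and i-Pr2NEt would give 3-(methoxymethoxy)-4,5-dimethoxybenzaldehyde F1. Lithium morpholide would mask the aldehyde in the flask as its α-amino alkoxide, n-BuLi would remove the C2 proton (the only free position ortho to the OMOM group, flanked by both directing groups) and I2 would give 2-iodo-3-(methoxymethoxy)-4,5-dimethoxybenzaldehyde F2. HCl in MeOH, then water, would cleave the acetal and return to the route at 2.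

3. Step 2. Reductive loss of iodine or hydride transfer to the aldehyde under hot methoxide may outrun the C–O coupling. Fallback from 1 through the same MOM ether F1 and the same C2 lithiation, but with trapping by B(OMe)3 and oxidation of the boronate with N-methylmorpholine N-oxide to 2-hydroxy-3-(methoxymethoxy)-4,5-dimethoxybenzaldehyde F3. O-methylation (MeI, K2CO3, DMF) would give 2,4,5-trimethoxy-3-(methoxymethoxy)benzaldehyde F4, and HCl in MeOH would cleave the MOM ether and return to the route at 3; the C2–O bond then comes from an aryllithium and no halide has to be displaced.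

Further compounds
F1 | step 1 | 3-(methoxymethoxy)-4,5-dimethoxybenzaldehyde | O=Cc1cc(OCOC)c(OC)c(OC)c1
F2 | step 1 | 2-iodo-3-(methoxymethoxy)-4,5-dimethoxybenzaldehyde | O=Cc1cc(OC)c(OC)c(OCOC)c1I
F3 | step 2 | 2-hydroxy-3-(methoxymethoxy)-4,5-dimethoxybenzaldehyde | O=Cc1cc(OC)c(OC)c(OCOC)c1O
F4 | step 2 | 2,4,5-trimethoxy-3-(methoxymethoxy)benzaldehyde | O=Cc1cc(OC)c(OC)c(OCOC)c1OC
F5 | step 6 | 3-hydroxy-2-[methoxy(methyl)carbamoyl]-5,6-dimethoxyphenyl 2,2-dimethylpropanoate | CON(C)C(=O)c1c(O)cc(OC)c(OC)c1OC(=O)C(C)(C)C
A1 | direct plan | 1-(2-hydroxy-4,5,6-trimethoxyphenyl)ethan-1-one | CC(=O)c1c(O)cc(OC)c(OC)c1OC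
A2 | direct plan | 5,6,7-trimethoxy-4H-chromen-4-one | O=c1ccoc2cc(OC)c(OC)c(OC)c12
A3 | direct plan | 1-bromo-2,4,5-trimethoxybenzene | COc1cc(OC)c(Br)cc1OC
A4 | direct plan | 3-bromo-2,5,6-trimethoxyphenol | Oc1c(OC)c(Br)cc(OC)c1OC
A5 | direct plan | 2-(3-hydroxy-2,4,5-trimethoxyphenyl)-5,6,7-trimethoxy-4H-chromen-4-one | COc1cc(-c2cc(=O)c3c(OC)c(OC)c(OC)cc3o2)c(OC)c(O)c1OC
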